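All runs are calculated from invented constants, and the scatter is random.

Between 3.00 min and 6.00 min in Monday's closed flask, the side product gains 3.4 percentage points, while complex with two exchanged loses a smaller 2.3 points.

| flask | starting complex | incoming ligand | leaving ligand | remark | time |
|---|---|---|---|---|---|
| Saturday's | 0.050 M | 0.045 M | 0.25 M | run made earlier |  |
| Monday's | 0.050 M | 0.045 M | 0.35 M | run made earlier |  |
| Sunday's | 0.050 M | 0.045 M | 0.55 M | run made earlier |  |
| red | 0.050 M | 0.0450 M | 0.250 M | one stirred flow tank at steady state, fed with the mixture as stated, mean residence time 5.0 min |  |
| amber | 0.050 M | 0.0450 M | 0.250 M | a closed flask charged with all of it at once and left for 5.0 min | 5.0 min |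
| violet | 0.050 M | 0.0450 M | 0.250 M | a tube with plug flow, the mixed feed as stated, residence time 5.0 min | 5.0 min |
| grey | 0.050 M | 0.0450 M (fed, over 4.00 min) | 0.250 M | a stirred flask in which incoming ligand is dosed at a steady rate over 4.00 min without added volume, worked up at 5.0 min | 5.0 min |

| run | time / min | complex with two exchanged / % | complex with three exchanged / % | side product / % |
|---|---|---|---|---|
| Saturday's | 0.200 | 6.8 | 2.2 | 0.2 |
| Saturday's | 0.667 | 12.2 | 2.5 | 1.3 |
| Saturday's | 1.00 | 13.9 | 4.5 | 1.3 |
| Saturday's | 1.50 | 16.5 | 5.1 | 3.3 |
| Saturday's | 2.50 | 16.6 | 7.5 | 4.1 |
| Saturday's | 3.00 | 17.5 | 7.1 | 4.3 |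
| Monday's | 1.00 | 13.4 | 3.6 | 0 |
| Monday's | 2.00 | 18.1 | 7.3 | 4.3 |
| Monday's | 3.00 | 16.1 | 7.1 | 5.4 |
| Monday's | 4.00 | 16.1 | 9.2 | 6.2 |
| Monday's | 5.00 | 15.6 | 6.7 | 8.3 |
| Monday's | 6.00 | 13.8 | 8.3 | 8.8 |
| Sunday's | 0.417 | 4.3 | 0.1 | 0 |
| Sunday's | 1.33 | 13.8 | 4.3 | 1.3 |
| Sunday's | 2.00 | 15.4 | 4.5 | 5.7 |
| Sunday's | 3.00 | 17.5 | 6.6 | 5.2 |
| Sunday's | 5.00 | 16.2 | 6.7 | 5.9 |
| Sunday's | 6.00 | 15.4 | 7.9 | 11.2 |

(scatter of a reading: 1 percentage point)

- percent here means starting complex units held: one side product counts as two
- the stated concentrations are those of everything mixed, before any reaction; amounts are the same in each set-up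
- steps that have been proposed: starting complex + incoming ligand <-> leaving ligand + complex with one exchanged; leaving ligand -> by-product carried off; complex with one exchanged + incoming ligand <-> leaving ligand + complex with two exchanged; complex with two exchanged + incoming ligand <-> leaving ligand + complex with three exchanged; starting complex + complex with two exchanged -> side product
- the feed brings no volume worth counting
- the earlier runs were made in a closed, stirred flask

1. the set-up with the highest share of complex with two exchanged in all that became complex with two exchanged or complex with three exchanged or side product, at the outlet or at the end ("none" if the first two lie within 2 percentage points) (red / amber / violet / grey / none)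
2. share of complex with two exchanged in all that became complex with two exchanged or complex with three exchanged or side product, at the outlet or at the end, red
3. share of complex with two exchanged in all that became complex with two exchanged or complex with three exchanged or side product, at the outlet or at the end, amber
4. share of complex with two exchanged in all that became complex with two exchanged or complex with three exchanged or side product, at the outlet or at the end, violet
5. share of complex with two exchanged in all that became complex with two exchanged or complex with three exchanged or side product, at the outlet or at the end, grey

Let B, C and O be the percentages held as complex with two exchanged, complex with three exchanged and side product. The proposed side-product step consumes one complex with two exchanged and one starting complex, and the side product counts as two units. Dividing the rate at which this step lowers B by the rate at which it raises O therefore gives 0.5, and time drops out. So B + 0.5O should stay level once the exchange steps no longer move B, and I judge that by whether C stands still.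

My doubt is whether C does stand still, since Monday's C moves by 1.2 points. That is close to the scatter of 1 point, so I accept it. The sum, read from the runs:

| Run | at 3.00 min | at 6.00 min |
|---|---|---|
| Saturday's | 19.7% | – |
| Monday's | 18.8% | 18.2% |
| Sunday's | 20.1% | 21.0% |

A second doubt is that leaving ligand might shift it, but Sunday's and Monday's values at 3.00 min differ by 1.3 points, again near the scatter. The mean is 19.6%, and I call it the ledger T, complex with two exchanged plus 0.5 of the side product.

The share, or selectivity, is then S = (T − 0.5O)/(T + 0.5O + C). For amber I take, as readings, O = 7.10% from Monday's and Sunday's values at 5.00 min and C = 7.40% from their values at 5.00 min and 6.00 min, which gives 52.5%. But the two O readings differ, and taken singly they give 49.5% and 55.5%, so that is my range. A slice of violet's tube lives through amber's history, so I expect the same there. For red and grey the readings give no T, and I commit to no figure.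

The forecast gives 40% for red, 52% for amber, 52% for violet and 57% for grey, with grey best, holding that “Closed flask and plug flow are kinetically identical”.

The simulation gives 50.2%, 51.1%, 51.1% and 60.2% in that order, with grey best, and amber falls inside my range.

    starting complex + incoming ligand ⇌ leaving ligand + complex with one exchanged (K = 2.70, k = 2.90 M⁻¹ s⁻¹)
    leaving ligand → by-product carried off (k = 0.0310 s⁻¹)
    complex with one exchanged + incoming ligand ⇌ leaving ligand + complex with two exchanged (K = 2.20, k = 20.0 M⁻¹ s⁻¹)
    complex with two exchanged + incoming ligand ⇌ leaving ligand + complex with three exchanged (K = 2.10, k = 1.20 M⁻¹ s⁻¹)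
    starting complex + complex with two exchanged → side product (k = 0.0400 M⁻¹ s⁻¹)

In amber, with the other concentrations as charged, the forward rate of the first exchange alone gives starting complex a half-life of 0.089 min, against 5.8 min for complex with two exchanged by the side-product step alone. At 5.00 min, amber's ledger stands at 20.2% and grey's at 22.2%.

Grey read at 8.00 min holds O = 11.8% and C = 5.86%, so grey's ledger, carried over from 5.00 min, gives B = 16.3% and S = 48.0%. The computed flask has B = 16.4% and S = 48.2%.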